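The constants at hand are the charges: the north-west flask, the one asked about, holds 0.050 M substrate against 5.0 mM free catalyst, or 10.0 substrate per catalyst, so its readings are best counted in catalyst rounds.

in all of them: substrate 0.050 M
- north-west: coupling partner 0.10 M; free catalyst 5 mM; temperature 110 °C; the very flask that is asked about, followed so far
- south-west: coupling partner 0.10 M; free catalyst 5 mM; temperature 95 °C; run made earlier
- flask: coupling partner 0.100 M; free catalyst 5.0 mM; temperature 110 °C; time 8.0 d

- north-west (time / d: target / %): 0.625: 13.4; 1.04: 16.9; 1.67: 17.9; 3.00: 19.2; 5.00: 20.0; 8.00: 22.5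
- south-west (time / d: target / %): 1.25: 10.8; 2.00: 14.8; 4.00: 21.2; 6.00: 21.6; 10.0: 19.6; 15.0: 17.4

(scatter of a reading: 0.3 percentage points)

- target, in percent of the substrate first charged, at 8.0 d
- what to do for the largest gain in target; "none" if nothing gains more than 2 percentage points (alder / birch / elm / larch / oak / none)
- target present, with what was taken out counted in, in percent of the substrate first charged, after birch
- target present, with what was taken out counted in, in percent of the substrate first charged, after larch

- alder: at 8.0 d add free catalyst, 100 % of the amount charged, then wait 8.0 d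
- birch: at 8.0 d take out 90 % of the target then present, then wait 8.0 d
- elm: at 8.0 d add coupling partner, 100 % of the amount charged, then wait 8.0 d
- larch: change nothing and wait 8.0 d more
- oak: at 8.0 d raise the temperature by 10 K, then wait 8.0 d

- target that was removed still counts
- the numbers in the tables scatter with a standard deviation of 0.3 percentage points
- additions bring no volume worth counting

1. At 8.00 d the north-west flask reads 22.5 %, which is 2.25 target per catalyst charged, the concentration of target divided by the charge of free catalyst, a standing turnover number.

2. The curve in that count: up to the first reading the flask gains 2.14 d⁻¹ on average. A knee follows near 1.04 d, at 1.69 per catalyst.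

3. Past the knee comes a creep. Between 3.00 d and 8.00 d the readings give 0.0660 d⁻¹, far slower than the start.

4. The count holds what stands, not what has passed through. The south-west run at 95 °C falls from 21.6 % at 6.00 d to 17.4 % at 15.0 d, a drop of 4.2 percentage points, more than the scatter of 0.3 points. So target in the south-west run goes somewhere, and no end level can be read yet.

5. The reckoning here takes the reading for now. If the creep holds for 8.0 d, larch ends at 27.8 %.

6. The forecast gives 22.4 % (21.8 % to 23 %) for now, 27.5 % for larch, 28 % for birch, and alder as best: “Fresh catalyst should therefore give a second burst”.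

7. The flask gives 22.4 % at 8.0 d, 28.2 % after larch and 40.3 % after birch. Its best option is oak, gaining 29 points, against 18 points for birch and 17 points for alder.

    substrate + catalyst intermediate A ⇌ catalyst intermediate B (K = 320 M⁻¹, k = 0.00620 M⁻¹ s⁻¹, Ea = 87.0 kJ mol⁻¹, ΔH = −58.0 kJ mol⁻¹)
    target ⇌ isomer of the product (K = 1.50, k = 1.40 × 10⁻⁵ s⁻¹, Ea = 116 kJ mol⁻¹, ΔH = −72.0 kJ mol⁻¹)
    catalyst intermediate B → by-product + catalyst intermediate C (k = 4.20 × 10⁻⁴ s⁻¹, Ea = 129 kJ mol⁻¹)
    coupling partner + free catalyst → catalyst intermediate A (k = 7.70 × 10⁻⁴ M⁻¹ s⁻¹, Ea = 87.0 kJ mol⁻¹)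
    catalyst intermediate C → free catalyst + target (k = 0.00170 s⁻¹, Ea = 103 kJ mol⁻¹)
    free catalyst ⇌ dormant form (K = 23.0, k = 1.60 × 10⁻⁵ s⁻¹, Ea = 129 kJ mol⁻¹, ΔH = −64.0 kJ mol⁻¹)
    (constants at 110 °C)

At 8.00 d the flask asked about holds 0.0273 M by-product, 5.46 per catalyst charged, beside 32.1 % isomer of the product, while its reading gave 2.25 target per catalyst. In the neighbour flask charged with 0.085 M substrate and the same free catalyst, 2.25 per catalyst gives 13.2 %, and that flask stands at 13.3 %.

The data are simulated for substances that don't exist.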